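**Plan**

1. Retrosynthetic cuts, in order: the ester goes back to a hydroxyethyl arm and the ketal configuration is left open. The O1–C6 bond of the 3,6-dihydro-1,2-dioxine is cut next (ring atoms O1, O2, C3 = ketal carbon, C4=C5, C6 = carbon with the arm), giving a hydroperoxy ketal joined through a Z alkene to an (R)-oxetane. The O2–C3 bond then goes back to a carbonyl oxide from ozonolysis of a methyl enol ether, and the enol ether C=C and the C3–alkyne bond are the two chain-joining cuts.
2. Enabling feature: C6 is a secondary allylic carbon carrying O1 and a two-carbon arm that ends in oxygen. This is the pattern left when a 2-alkenyl oxetane is opened at its allylic carbon by a peroxide oxygen, and C3, the cis C4=C5 bond and O2 hold that oxygen at the right distance.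
3. Forward order: (R)-alkynyl oxetane (3 steps) plus a C17 Weinreb amide give an ynone, then the enol ether, the Z diene and the hydroperoxy ketal. Closure of the only ring follows, then acid, methyl ester and ketal equilibration.
4. Stereochemistry: C6 comes from a Noyori transfer hydrogenation (R, kept in the oxetane) and is inverted to S in the ring closure. The Z alkene comes from Lindlar reduction. The ketal carbon is set last by acid-catalysed methanol exchange and separation of the two epimers.

Key step: step 9

Remarks on the chemistry: systematic names number the ring from the arm carbon (position 3) to the ketal carbon (position 6), so C6 of the plan is position 3 in the names. Compounds 13 to 17 are mixtures of the two ketal epimers and are written with that centre undefined. The sense of induction in step 2 is assumed to follow that of other alkynyl ketones with this catalyst family.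

**Route**

Step 1
Reactants: 1 3-chloropropanoyl chloride; 2 bis(trimethylsilyl)acetylene
Product: 3 5-chloro-1-(trimethylsilyl)pent-1-yn-3-one
Conditions: AlCl3 (1.1 equiv), CH2Cl2, 0 °C; cold 1 M HCl work-up
Reagents that add atoms: none
Why: Friedel–Crafts-type acylation of an alkynylsilane, in which the AlCl3-activated acyl chloride attacks the silylated alkyne and ipso loss of one Me3Si group gives the ynone, whose deactivated triple bond keeps the second silyl group.

Step 2
Reactants: 3 5-chloro-1-(trimethylsilyl)pent-1-yn-3-one
Product: 4 (3R)-5-chloro-1-(trimethylsilyl)pent-1-yn-3-ol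
Conditions: Ru[(R,R)-TsNCHPhCHPhNH](η6-p-cymene) (1 mol%), i-PrOH, 25 °C
Reagents that add atoms: none
Why: Noyori asymmetric transfer hydrogenation of an alkynyl ketone, where the alkyne takes the place of the aryl group in the six-membered hydride-transfer transition state so that the (R,R)-complex should give the (R)-carbinol, and the base-free amido complex avoids loss of HCl from the β-chloro ketone.

Step 3
Reactants: 4 (3R)-5-chloro-1-(trimethylsilyl)pent-1-yn-3-ol
Product: 5 trimethyl{[(2R)-oxetan-2-yl]ethynyl}silane
Conditions: NaH (1.2 equiv), THF, 0 → 40 °C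
Reagents that add atoms: none
Why: Intramolecular Williamson etherification (4-exo-tet) in which the alkoxide displaces the primary chloride, so the C–O bond at the stereocentre is untouched and (R) is retained, while a non-nucleophilic base keeps the C–Si bond that makes the oxetane easy to handle.

Step 4
Reactants: 6 heptadecanoyl chloride
Product: 7 N-methoxy-N-methylheptadecanamide
Conditions: MeNH(OMe)·HCl, K2CO3, CH2Cl2/H2O, 0 → 20 °C
Reagents that add atoms: N,O-dimethylhydroxylamine hydrochloride, CNOC.Cl
Why: Schotten–Baumann acylation of the hydroxylamine gives the Weinreb amide needed for a single acyl transfer in the next step.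

Step 5
Reactants: 5 trimethyl{[(2R)-oxetan-2-yl]ethynyl}silane; 7 N-methoxy-N-methylheptadecanamide
Product: 9 1-[(2R)-oxetan-2-yl]nonadec-1-yn-3-one, via lithium acetylide 8 (not isolated)
Conditions: MeLi·LiBr (0.98 equiv), THF, 0 → 20 °C; then 7, −78 → 0 °C; aq NH4Cl
Reagents that add atoms: none
Why: MeLi cleaves the alkynyl C–Si bond to the lithium acetylide, which adds only once to the Weinreb amide (Weinreb ketone synthesis) because the ynone is released only on aqueous work-up, and the oxetane stereocentre is not involved.

Step 6
Reactants: 9 1-[(2R)-oxetan-2-yl]nonadec-1-yn-3-one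
Product: 10 (2R)-2-[3-(methoxymethylidene)nonadec-1-yn-1-yl]oxetane (E/Z mixture at the enol ether)
Conditions: Ph3P+CH2OMe Cl−, KN(SiMe3)2, THF, 0 °C; then 9, −78 → 0 °C
Reagents that add atoms: (methoxymethyl)triphenylphosphonium chloride, [Cl-].COC[P+](c1ccccc1)(c1ccccc1)c1ccccc1
Why: Wittig olefination with the non-stabilised methoxymethylene ylide turns the ynone carbonyl into a methyl enol ether (its geometry is irrelevant because that carbon is excised in step 8), and addition of the ketone to preformed ylide at −78 °C keeps free base away from the acidic propargylic C–H of the oxetane carbon.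

Step 7
Reactants: 10 (2R)-2-[3-(methoxymethylidene)nonadec-1-yn-1-yl]oxetane
Product: 11 (2R)-2-[(1Z)-3-(methoxymethylidene)nonadec-1-en-1-yl]oxetane
Conditions: H2 (1 atm), Pd/CaCO3 poisoned with Pb(OAc)2, quinoline, hexane/EtOAc, 20 °C
Reagents that add atoms: none
Why: Lindlar semihydrogenation delivers both hydrogens to one face of the alkyne on the poisoned palladium surface and should give the Z alkene without touching the enol ether or the oxetane.

Step 8
Reactants: 11 (2R)-2-[(1Z)-3-(methoxymethylidene)nonadec-1-en-1-yl]oxetane
Product: 13 (2R)-2-[(1Z)-3-hydroperoxy-3-methoxynonadec-1-en-1-yl]oxetane as both ketal epimers, via carbonyl oxide 12 (not isolated)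
Conditions: O3 (1.0 equiv, titrated solution in CH2Cl2), CH2Cl2/MeOH 4:1, −78 °C; Ar purge, no reductant; used promptly
Reagents that add atoms: ozone, [O-][O+]=O; methanol, CO
Why: Criegee ozonolysis with solvent capture, in which ozone should add to the enol ether as the most electron-rich π bond (the Z alkene is deactivated by its allylic C–O bond and twisted out of conjugation by the substituent on the neighbouring carbon), the primary ozonide of an enol ether cleaves in one direction to methyl formate and the ketone O-oxide, and methanol adds to that carbonyl oxide to give the hydroperoxy ketal without any need for control at the ketal carbon.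

Step 9
Reactants: 13 (2R)-2-[(1Z)-3-hydroperoxy-3-methoxynonadec-1-en-1-yl]oxetane
Product: 14 2-[(3S)-6-hexadecyl-6-methoxy-3,6-dihydro-1,2-dioxin-3-yl]ethan-1-ol as both ketal epimers (one of them the 3S,6S compound)
Conditions: Yb(OSO2CF3)3 (20 mol%), CH2Cl2, −20 → 0 °C; aq NaHCO3
Reagents that add atoms: none
Why: Proposed new method: Yb(OSO2CF3)3 binds the oxetane oxygen and the terminal hydroperoxide oxygen displaces it from the rear of the allylic carbon C6 (SN2), the closest known reaction type being the Lewis acid-promoted intramolecular exo opening of oxetanes by hydroperoxides and hydroperoxy ketals that gives saturated 1,2-dioxolanes and 1,2-dioxanes with inversion; a 2-alkenyl oxetane and a 3,6-dihydro-1,2-dioxine product have not been shown. The dioxine ring closes in a 6-exo-tet mode, the breaking C6–O bond lying outside the new ring, helped by release of the oxetane strain and by the Z alkene, which holds the oxygen and C6 within bonding distance. The new C6 stereocentre is controlled by the (R)-oxetane carbon from step 2, which is inverted to S, while the ketal carbon is a spectator and stays a mixture. Regioselectivity is secured by the tether, since attack at the oxetane CH2 would need an eight-membered ring and SN2' attack at C4 a four-membered peroxide. The step also needs substitution to outrun ionisation at C6 or at the allylic ketal carbon (racemisation, Hock-type cleavage), which a catalytic and only mildly Lewis acidic lanthanide triflate, low temperature and an alkene flanked by two oxygen-bearing carbons should favour.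

Step 10
Reactants: 14 2-[(3S)-6-hexadecyl-6-methoxy-3,6-dihydro-1,2-dioxin-3-yl]ethan-1-ol
Product: 16 2-[(3S)-6-hexadecyl-6-methoxy-3,6-dihydro-1,2-dioxin-3-yl]acetic acid as both ketal epimers, via aldehyde 15 (not isolated)
Conditions: TEMPO (20 mol%), PhI(OAc)2 (2.2 equiv), CH2Cl2/MeCN/H2O, 0 → 20 °C
Reagents that add atoms: water, O
Why: Oxoammonium oxidation (TEMPO/PhI(OAc)2) in the presence of water takes the primary alcohol through the aldehyde and its hydrate to the acid without base, so the dialkyl peroxide, the ring alkene and the base-sensitive C–H next to the peroxide should survive, and any ketal that hydrolyses is re-formed in step 12.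

Step 11
Reactants: 16 2-[(3S)-6-hexadecyl-6-methoxy-3,6-dihydro-1,2-dioxin-3-yl]acetic acid
Product: 17 methyl 2-[(3S)-6-hexadecyl-6-methoxy-3,6-dihydro-1,2-dioxin-3-yl]acetate as both ketal epimers
Conditions: Me3SiCHN2, toluene/MeOH 4:1, 0 °C
Reagents that add atoms: trimethylsilyldiazomethane, C[Si](C)(C)C=[N+]=[N-]
Why: Esterification with trimethylsilyldiazomethane in methanol is neutral and fast, so neither the peroxide nor the ketal should be disturbed.

Step 12
Reactants: 17 methyl 2-[(3S)-6-hexadecyl-6-methoxy-3,6-dihydro-1,2-dioxin-3-yl]acetate (ketal epimer mixture)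
Product: 18 methyl 2-[(3S,6S)-6-hexadecyl-6-methoxy-3,6-dihydro-1,2-dioxin-3-yl]acetate (6-epi-chondrillin)
Conditions: TsOH·H2O (10 mol%), MeOH, 20 °C; chromatography, other epimer resubjected
Reagents that add atoms: methanol, CO
Why: Acid-catalysed ketal exchange through a ring peroxycarbenium ion (stabilised by O2 and the C4=C5 bond) lets methanol re-add from either face, the equilibrium is expected to favour the epimer with a pseudoaxial methoxy group (anomeric effect) and both carbon chains pseudoequatorial, which is 18, and C6 lies outside the cation and keeps its S configuration.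

**Compound list**

1 | 3-chloropropanoyl chloride | ClCCC(Cl)=O | starting material
2 | bis(trimethylsilyl)acetylene | C[Si](C)(C)C#C[Si](C)(C)C | starting material
3 | 5-chloro-1-(trimethylsilyl)pent-1-yn-3-one | C[Si](C)(C)C#CC(=O)CCCl | intermediate
4 | (3R)-5-chloro-1-(trimethylsilyl)pent-1-yn-3-ol | C[Si](C)(C)C#C[C@H](O)CCCl | intermediate
5 | trimethyl{[(2R)-oxetan-2-yl]ethynyl}silane | C[Si](C)(C)C#C[C@@H]1OCC1 | intermediate
6 | heptadecanoyl chloride | CCCCCCCCCCCCCCCCC(Cl)=O | starting material
7 | N-methoxy-N-methylheptadecanamide | CCCCCCCCCCCCCCCCC(=O)N(C)OC | intermediate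
8 | lithium [(2R)-oxetan-2-yl]ethynide | [Li]C#C[C@@H]1OCC1 | intermediate (not isolated)
9 | 1-[(2R)-oxetan-2-yl]nonadec-1-yn-3-one | CCCCCCCCCCCCCCCCC(=O)C#C[C@@H]1OCC1 | intermediate
10 | (2R)-2-[3-(methoxymethylidene)nonadec-1-yn-1-yl]oxetane (E/Z mixture at the enol ether) | CCCCCCCCCCCCCCCCC(=COC)C#C[C@@H]1OCC1 | intermediate
11 | (2R)-2-[(1Z)-3-(methoxymethylidene)nonadec-1-en-1-yl]oxetane | CCCCCCCCCCCCCCCCC(=COC)/C=C\[C@@H]1OCC1 | intermediate
12 | (1Z)-1-[(2R)-oxetan-2-yl]nonadec-1-en-3-one O-oxide (carbonyl oxide) | CCCCCCCCCCCCCCCCC(=[O+][O-])/C=C\[C@@H]1OCC1 | intermediate (not isolated)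
13 | (2R)-2-[(1Z)-3-hydroperoxy-3-methoxynonadec-1-en-1-yl]oxetane (both ketal configurations) | CCCCCCCCCCCCCCCCC(OC)(OO)/C=C\[C@@H]1OCC1 | intermediate
14 | 2-[(3S)-6-hexadecyl-6-methoxy-3,6-dihydro-1,2-dioxin-3-yl]ethan-1-ol (both ketal epimers, one of them 3S,6S) | CCCCCCCCCCCCCCCCC1(OC)C=C[C@H](CCO)OO1 | intermediate
15 | 2-[(3S)-6-hexadecyl-6-methoxy-3,6-dihydro-1,2-dioxin-3-yl]acetaldehyde (both ketal epimers) | CCCCCCCCCCCCCCCCC1(OC)C=C[C@H](CC=O)OO1 | intermediate (not isolated)
16 | 2-[(3S)-6-hexadecyl-6-methoxy-3,6-dihydro-1,2-dioxin-3-yl]acetic acid (both ketal epimers) | CCCCCCCCCCCCCCCCC1(OC)C=C[C@H](CC(=O)O)OO1 | intermediate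
17 | methyl 2-[(3S)-6-hexadecyl-6-methoxy-3,6-dihydro-1,2-dioxin-3-yl]acetate (both ketal epimers) | CCCCCCCCCCCCCCCCC1(OC)C=C[C@H](CC(=O)OC)OO1 | intermediate
18 | methyl 2-[(3S,6S)-6-hexadecyl-6-methoxy-3,6-dihydro-1,2-dioxin-3-yl]acetate (6-epi-chondrillin) | CCCCCCCCCCCCCCCC[C@@]1(OC)C=C[C@H](CC(=O)OC)OO1 | target

**Step count**

Total: 12 steps. Longest linear sequence: 11 steps (steps 1–3 and 5–12; step 4 is a one-step side branch).

**Steps most likely to fail**

Step 9 (the proposed ring closure). The Lewis acid may ionise the allylic peroxyketal or C6 instead of promoting clean displacement, which would lead to Hock-type cleavage, loss of configuration at C6, or capture of the ketal cation by the freed hydroxyethyl arm. The fallback uses only known reaction types, sets out from 5 and comes back at 14: the peroxide oxygen is put on C6 intermolecularly before the chain is attached, and the ring is closed by ketal formation instead. Lewis acid-mediated opening of the oxetane 5 with anhydrous H2O2 in Et2O (Me3SiOSO2CF3 cat., −78 °C) should occur at the propargylic carbon with inversion to give (3S)-3-hydroperoxy-5-(trimethylsilyl)pent-4-yn-1-ol F1. 2-Methoxypropene with pyridinium p-toluenesulfonate caps both OOH and OH to give {(3S)-5-[(2-methoxypropan-2-yl)oxy]-3-[(2-methoxypropan-2-yl)peroxy]pent-1-yn-1-yl}trimethylsilane F2. Bu4NF buffered with AcOH removes the C-silyl group to give (3S)-5-[(2-methoxypropan-2-yl)oxy]-3-[(2-methoxypropan-2-yl)peroxy]pent-1-yne F3. Acylation of the terminal alkyne with 6 (PdCl2(PPh3)2, CuI, Et3N, THF, 0 °C) gives (3S)-1-[(2-methoxypropan-2-yl)oxy]-3-[(2-methoxypropan-2-yl)peroxy]docos-4-yn-6-one F4. Brief semihydrogenation over Pd/CaCO3 poisoned with Pb(OAc)2 gives (3S,4Z)-1-[(2-methoxypropan-2-yl)oxy]-3-[(2-methoxypropan-2-yl)peroxy]docos-4-en-6-one F5. TsOH in methanol then removes both caps, the (Z)-4-hydroperoxy enone closes to the cyclic peroxyhemiketal and is converted in the same pot into the methyl ketal 14.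

Step 8 (ozonolysis). Ozone may also consume the Z alkene or add across the far double bond of the dienol ether, or the vinyl carbonyl oxide may cyclise before methanol traps it. The fallback avoids ozone, sets out from 9 and comes back at 13. Ketalisation of 9 with HC(OMe)3 in MeOH (pyridinium p-toluenesulfonate cat.) gives (2R)-2-(3,3-dimethoxynonadec-1-yn-1-yl)oxetane F6. Semihydrogenation over Pd/CaCO3 poisoned with Pb(OAc)2 gives (2R)-2-[(1Z)-3,3-dimethoxynonadec-1-en-1-yl]oxetane F7. Acid-catalysed exchange of one methoxy group for a hydroperoxy group with anhydrous H2O2 in Et2O (camphorsulfonic acid cat., −20 °C) gives 13.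

Step 6 (Wittig reaction on the ynone). The ylide may act as a base, removing the propargylic proton at the oxetane carbon with erosion of enantiomeric purity, or add in conjugate fashion instead of at the carbonyl group. The fallback never forms the ynone, sets out from 5 and comes back at 13, at the price of a less selective ozonolysis. K2CO3 in MeOH removes the silyl group to give (2R)-2-ethynyloxetane F8, kept in solution. Commercial 1-octadecyne is converted by bromoboration with B-bromo-9-borabicyclo[3.3.1]nonane and protonolysis with AcOH into 2-bromooctadec-1-ene F9. Sonogashira coupling of the two (PdCl2(PPh3)2, CuI, i-Pr2NH) gives (2R)-2-(3-methylidenenonadec-1-yn-1-yl)oxetane F10. Semihydrogenation over Pd/CaCO3 poisoned with Pb(OAc)2 gives (2R)-2-[(1Z)-3-methylidenenonadec-1-en-1-yl]oxetane F11. Ozonolysis with one measured equivalent of ozone in CH2Cl2/MeOH at −78 °C cleaves the 1,1-disubstituted alkene and gives 13.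

**Further compounds**

F1 | step 9 | (3S)-3-hydroperoxy-5-(trimethylsilyl)pent-4-yn-1-ol | C[Si](C)(C)C#C[C@H](CCO)OO
F2 | step 9 | {(3S)-5-[(2-methoxypropan-2-yl)oxy]-3-[(2-methoxypropan-2-yl)peroxy]pent-1-yn-1-yl}trimethylsilane | C[Si](C)(C)C#C[C@H](CCOC(C)(C)OC)OOC(C)(C)OC
F3 | step 9 | (3S)-5-[(2-methoxypropan-2-yl)oxy]-3-[(2-methoxypropan-2-yl)peroxy]pent-1-yne | C#C[C@H](CCOC(C)(C)OC)OOC(C)(C)OC
F4 | step 9 | (3S)-1-[(2-methoxypropan-2-yl)oxy]-3-[(2-methoxypropan-2-yl)peroxy]docos-4-yn-6-one | CCCCCCCCCCCCCCCCC(=O)C#C[C@H](CCOC(C)(C)OC)OOC(C)(C)OC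
F5 | step 9 | (3S,4Z)-1-[(2-methoxypropan-2-yl)oxy]-3-[(2-methoxypropan-2-yl)peroxy]docos-4-en-6-one | CCCCCCCCCCCCCCCCC(=O)/C=C\[C@H](CCOC(C)(C)OC)OOC(C)(C)OC
F6 | step 8 | (2R)-2-(3,3-dimethoxynonadec-1-yn-1-yl)oxetane | CCCCCCCCCCCCCCCCC(OC)(OC)C#C[C@@H]1OCC1
F7 | step 8 | (2R)-2-[(1Z)-3,3-dimethoxynonadec-1-en-1-yl]oxetane | CCCCCCCCCCCCCCCCC(OC)(OC)/C=C\[C@@H]1OCC1
F8 | step 6 | (2R)-2-ethynyloxetane | C#C[C@@H]1OCC1
F9 | step 6 | 2-bromooctadec-1-ene | CCCCCCCCCCCCCCCCC(Br)=C
F10 | step 6 | (2R)-2-(3-methylidenenonadec-1-yn-1-yl)oxetane | CCCCCCCCCCCCCCCCC(=C)C#C[C@@H]1OCC1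
F11 | step 6 | (2R)-2-[(1Z)-3-methylidenenonadec-1-en-1-yl]oxetane | CCCCCCCCCCCCCCCCC(=C)/C=C\[C@@H]1OCC1
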